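**Target:** (2S)-5,7-dihydroxy-2-{4-methoxy-3-[(E)-3-methylbuta-1,3-dienyl]-5-(3-methylbut-2-enyl)phenyl}chroman-4-one, C26H28O5. It has one stereocentre, C2. In the given SMILES the CIP order O1 > C1′ > C3 > H reads as S.

## Retrosynthetic overview
1. Target 16 comes from bis-silyl flavanone 15 by buffered desilylation, so nothing strongly acidic or basic follows the stereocentre.
2. The key disconnection is C2–C1′, not the chalcone aldol/oxa-Michael bonds. A Rh(I)/(S)-bisphosphine enantioselective 1,4-addition of the fully decorated arylboronic acid 11 to the intact chromone 14 sets C2 (S) directly.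
3. Boronic acid 11 comes from 5-bromosalicylaldehyde through three orthogonal handles: CHO → E-diene (HWE), C–I → prenyl (Mg/Cu), C–Br → B(OH)2.
4. Chromone 14 comes from 5,7-dihydroxychromone by bis-silylation.
5. Ring order: no ring is built. The A/C benzopyranone and the B ring are bought intact and joined in step 7.

**Assumption:** 5,7-dihydroxychromone (CAS 31721-94-5) is taken as a catalogue compound.

## Route

**Step 1**
Reactants: 1, 5-bromosalicylaldehyde; 2, N-iodosuccinimide
Product: 3, 5-bromo-2-hydroxy-3-iodobenzaldehyde
Conditions: NIS (1.05 equiv), cat. TFA, MeCN, rt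
Reagents that add atoms: N-iodosuccinimide, O=C1CCC(=O)N1I
Why: Electrophilic aromatic iodination, in which the OH directs ortho/para; para carries Br and one ortho carries CHO, so only C3 is open.

**Step 2**
Reactants: 3; 4, iodomethane
Product: 5, 5-bromo-3-iodo-2-methoxybenzaldehyde
Conditions: MeI (1.5 equiv), K2CO3, DMF, rt
Reagents that add atoms: iodomethane, CI
Why: Williamson etherification of an acidic phenoxide installs the 4′-OMe and removes the only acidic proton before the organometallic steps.

**Step 3**
Reactants: 5; 6, diethyl (2-methylallyl)phosphonate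
Product: 7, 5-bromo-1-iodo-2-methoxy-3-[(1E)-3-methylbuta-1,3-dien-1-yl]benzene
Conditions: 6 (1.25 equiv), n-BuLi (1.15 equiv), THF, −78 °C; add 5; then DMPU (3 equiv), −78 °C → rt
Reagents that add atoms: diethyl (2-methylallyl)phosphonate, C=C(C)CP(=O)(OCC)OCC
Why: Horner–Wadsworth–Emmons olefination with an allylic phosphonate proceeds by α-attack on the aryl aldehyde and DMPU-assisted elimination to give the E-diene, and because n-BuLi is kept below the phosphonate loading, C–I and C–Br are untouched.

**Step 4**
Reactants: 7; 8, prenyl bromide (1-bromo-3-methylbut-2-ene)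
Product: 9, 5-bromo-2-methoxy-1-[(1E)-3-methylbuta-1,3-dien-1-yl]-3-(3-methylbut-2-en-1-yl)benzene
Conditions: i-PrMgCl·LiCl (1.1 equiv), THF, −40 °C; CuI (10 mol %), 8 (1.5 equiv), −40 → 0 °C
Reagents that add atoms: prenyl bromide, CC(C)=CCBr
Why: Knochel iodine–magnesium exchange (I far faster than Br, assisted by the ortho-OMe) followed by Cu-catalysed SN2 allylic substitution at the unhindered CH2 of prenyl bromide gives the linear prenyl arene, and the diene is inert to ArMgX at this temperature.

**Step 5**
Reactants: 9; 10, triisopropyl borate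
Product: 11, {4-methoxy-3-[(1E)-3-methylbuta-1,3-dien-1-yl]-5-(3-methylbut-2-en-1-yl)phenyl}boronic acid
Conditions: 10 (1.5 equiv) premixed with 9, THF/toluene, −78 °C, n-BuLi (1.15 equiv) added last; sat. aq NH4Cl to pH ≈ 6; trace BHT, used directly
Reagents that add atoms: triisopropyl borate, CC(C)OB(OC(C)C)OC(C)C; water, O
Why: Bromine–lithium exchange/borylation under in-situ-quench conditions traps the aryllithium as it forms, so it cannot add to the aryl diene, and the mild hydrolysis spares the acid-sensitive diene.

**Step 6**
Reactants: 12, 5,7-dihydroxy-4H-chromen-4-one; 13, tert-butyldimethylsilyl triflate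
Product: 14, 5,7-bis[(tert-butyldimethylsilyl)oxy]-4H-chromen-4-one
Conditions: TBSOTf (2.6 equiv), 2,6-lutidine (4 equiv), CH2Cl2, 0 °C → rt
Reagents that add atoms: TBSOTf, CC(C)(C)[Si](C)(C)OS(=O)(=O)C(F)(F)F
Why: O-silylation with the triflate is strong enough to cap the chelated 5-OH as well as the acidic 7-OH, and silyl ethers donate less than alkyl ethers, which keeps the enone electrophilic.

**Step 7 (key step)**
Reactants: 11 (1.5 equiv); 14 (1.0 equiv)
Product: 15, (2S)-5,7-bis[(tert-butyldimethylsilyl)oxy]-2-{4-methoxy-3-[(1E)-3-methylbuta-1,3-dien-1-yl]-5-(3-methylbut-2-en-1-yl)phenyl}chroman-4-one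
Conditions: [Rh(OH)((S)-MeO-F12-BIPHEP)]2 (3 mol % Rh, preformed from [RhCl(C2H4)2]2, ligand and aq KOH), degassed toluene/H2O 10:1, 25–30 °C, no added base
Reagents that add atoms: boronic acid 11 (transfers the aryl group), C=C(C)/C=C/c1cc(B(O)O)cc(CC=C(C)C)c1OC; water supplies only H
Why: Hayashi–Miyaura Rh-catalysed asymmetric 1,4-addition to a chromone, where the electron-poor chelating bisphosphine allows room-temperature turnover and resists displacement by the substrate diene, and the (S)-biaryl ligand should deliver aryl to the same enone face as in the (S)-BINAP/cyclohexenone case, which maps onto (2S) here.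
Check on the sense of induction: confirm it by CD and chiral HPLC. The antipodal ligand is equally available if the sense is reversed.

**Step 8**
Reactants: 15
Product: 16, (2S)-5,7-dihydroxy-2-{4-methoxy-3-[(1E)-3-methylbuta-1,3-dien-1-yl]-5-(3-methylbut-2-en-1-yl)phenyl}chroman-4-one (target)
Conditions: TBAF/AcOH (1:1.2, 2.5 equiv), THF, 0 °C, 20 min
Reagents that add atoms: none
Why: Fluoride desilylation of aryl silyl ethers under acetic acid buffering avoids both enolate/retro-oxa-Michael racemisation at C2 and protonation of the diene, and the aryl OMe, prenyl and diene groups are inert.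

## Compound list
| No. | Name | SMILES | Role |
|---|---|---|---|
| 1 | 5-bromosalicylaldehyde | O=Cc1cc(Br)ccc1O | starting material |
| 2 | N-iodosuccinimide | O=C1CCC(=O)N1I | starting material (reagent) |
| 3 | 5-bromo-2-hydroxy-3-iodobenzaldehyde | O=Cc1cc(Br)cc(I)c1O | intermediate |
| 4 | iodomethane | CI | starting material (reagent) |
| 5 | 5-bromo-3-iodo-2-methoxybenzaldehyde | O=Cc1cc(Br)cc(I)c1OC | intermediate |
| 6 | diethyl (2-methylallyl)phosphonate | C=C(C)CP(=O)(OCC)OCC | starting material |
| 7 | 5-bromo-1-iodo-2-methoxy-3-[(E)-3-methylbuta-1,3-dienyl]benzene | C=C(C)/C=C/c1cc(Br)cc(I)c1OC | intermediate |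
| 8 | prenyl bromide | CC(C)=CCBr | starting material |
| 9 | 5-bromo-2-methoxy-1-[(E)-3-methylbuta-1,3-dienyl]-3-prenylbenzene | C=C(C)/C=C/c1cc(Br)cc(CC=C(C)C)c1OC | intermediate |
| 10 | triisopropyl borate | CC(C)OB(OC(C)C)OC(C)C | starting material (reagent) |
| 11 | {4-methoxy-3-[(E)-3-methylbuta-1,3-dienyl]-5-prenylphenyl}boronic acid | C=C(C)/C=C/c1cc(B(O)O)cc(CC=C(C)C)c1OC | intermediate |
| 12 | 5,7-dihydroxy-4H-chromen-4-one | O=c1ccoc2cc(O)cc(O)c12 | starting material |
| 13 | tert-butyldimethylsilyl triflate | CC(C)(C)[Si](C)(C)OS(=O)(=O)C(F)(F)F | starting material (reagent) |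
| 14 | 5,7-bis(TBSO)-4H-chromen-4-one | O=c1ccoc2cc(O[Si](C)(C)C(C)(C)C)cc(O[Si](C)(C)C(C)(C)C)c12 | intermediate |
| 15 | (2S)-5,7-bis(TBSO) flavanone | C=C(C)/C=C/c1cc([C@@H]2CC(=O)c3c(O[Si](C)(C)C(C)(C)C)cc(O[Si](C)(C)C(C)(C)C)cc3O2)cc(CC=C(C)C)c1OC | intermediate |
| 16 | (2S)-target flavanone | C=C(C)/C=C/c1cc([C@@H]2CC(=O)c3c(O)cc(O)cc3O2)cc(CC=C(C)C)c1OC | target |

## Summary
Total steps: 8. Longest linear sequence: 7 (steps 1–5, 7, 8).

**Steps most likely to fail**
1. **Step 7.**
   - Risks: the free 1,3-diene may bind Rh or be arylated, the electron-rich chromone may react slowly, and the boronic acid may protodeboronate.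
   - Fallback: install the diene after the stereocentre is set. 2,6-Dibromoanisole is mono-prenylated (Br/Li, then Cu). Ir-catalysed C–H borylation then goes to the only unhindered C–H, para to OMe. The same Rh addition is run with this bromoaryl boronate. A base-free Stille coupling with (E)-tributyl(3-methylbuta-1,3-dienyl)stannane and desilylation complete the route.
2. **Step 3.**
   - Risks: the allylic phosphonate HWE may give a low yield, γ-attack or E/Z erosion.
   - Fallback: form the diene by cross-coupling instead of olefination. 4-Bromo-2,6-diiodoanisole undergoes mono I/Mg exchange and prenylation. An iodide-selective Suzuki coupling follows with (E)-(3-methylbuta-1,3-dienyl)Bpin, made by Zr-catalysed syn-hydroboration of 2-methylbut-1-en-3-yne, which fixes the E geometry. This converges on 9.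
3. **Step 5.**
   - Risk: the organolithium may add to or polymerise the aryl diene.
   - Fallback: avoid carbanions. Pd-catalysed Miyaura borylation of 9 (B2pin2, Pd(dppf)Cl2, KOAc) is followed by KHF2, and the resulting potassium aryltrifluoroborate is used as the aryl donor in the Rh addition.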